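The numbers in the tables were computed with constants of no real substance; noise was put on by code.

At 100 °C, a time of 6.0 h is judged here against the clocks of the teal run, which is the asked flask followed so far, so the useful question is how many half-times of the rise in target fit into it.

| setting | teal | red | flask |
|---|---|---|---|
| substrate | 0.081 M | 0.081 M | 0.081 M |
| coupling partner | 2.5 equiv | 1.2 equiv | 2.50 equiv |
| temperature | 100 °C | 106 °C | 100 °C |
| remark | the very flask that is asked about, followed so far | run made earlier |  |
| time |  |  | 6.0 h |

- teal (time / min: target / %, substrate / %): 25.0: 8.7, 0.9; 80.0: 16.4, 0; 120: 18.4, 0; 180: 18.3, 1.2; 300: 17.5, 0.2
- red (time / min: target / %, substrate / %): 3.00: 1.2, 40.8; 6.00: 5.3, 15.0; 12.0: 9.7, 1.6; 20.0: 16.4, 1.5; 40.0: 26.0, 0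

(readings scatter by 1 percentage point)

- target, in percent of the substrate first charged, at 6.0 h
- what to do for the largest gain in target; "none" if nothing gains more than 2 percentage points (south-west / east / south-east / south / none)
- target present, with what was taken out counted in, in percent of the substrate first charged, after south-west
- target present, with what was taken out counted in, in percent of the substrate first charged, after south-east

- south-west: at 6.0 h take out 90% of the target then present, then wait 12 h
- east: at 6.0 h raise the temperature by 20 K, then wait 12 h
- south-east: at 6.0 h add coupling partner, 50.0% of the amount charged, then wait 12 h
- south: change nothing and wait 12 h more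

- removed target is counted in
- additions bring no volume worth counting

The first clock belongs to substrate, the limiting reagent: the red run, 106 °C hot, falls to 15.0% at 6.00 min, which reads as a half-life of 2.19 min in that hotter flask, and the teal run already reads 0.9% at 25.0 min. Target comes next and more slowly. Its last three teal readings average a plateau P of 18.1%, and the reading of 8.7% is about half of that, so the half-time τ of the rise is read as 25.0 min, longer than the substrate clock. The asked time is longer still, and the count of half-times N, the asked time divided by τ, is 14.4.

The gap still open at the asked time is, by this reckoning, P halved N times, about 8.4 × 10⁻⁴ percentage points, which is less than the margin of 2 points. The red run, which differs from the teal run in both partner and temperature, reads 26.0% at 40.0 min with 1.2 equiv of partner, more than P, so this reckoning takes P as a split made before the asked time rather than a ceiling on target. With the rise taken as ended at that count, this reckoning commits to P for the present value and for both counted-in values, with no option worth taking. The readings cannot themselves exclude a stall.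

The forecast gives 18%, 18.5% after south-west, 17.8% after south-east, and none as the choice, with the words "Heating a dead system gives little." Its two counted-in values stand on either side of P , and its grounds differ from this reckoning, which speaks of a finished split and not of a dead system.

The flask gives 18.0%, with 18.0% after south-west and 18.0% after south-east, and the choice is none.

    substrate → intermediate A (k = 0.160 /min, Ea = 113 kJ/mol)
    coupling partner + intermediate A → side product A (k = 0.190 /M/min, Ea = 76.0 kJ/mol)
    substrate → intermediate B (k = 0.0120 /min, Ea = 110 kJ/mol)
    intermediate A → target (k = 0.00770 /min, Ea = 113 kJ/mol)
    coupling partner + intermediate B → side product B (k = 0.0400 /M/min, Ea = 94.0 kJ/mol)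
    (constants at 100 °C)

Intermediate A, the species before target, stands at 0% at 360 min. Back at 36.0 min the count is 1.44, which puts target at 11.4% by the reckoning, and the flask holds 12.0%. The neighbour flask with 0.620 equiv of partner holds 1.35% of intermediate A at 360 min, more than the gap reckoned from N for the asked flask, and its target stands at 52.1%.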